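The cyclohexadienone (acylfilicinic acid) ring is read as a cyclised polyketide: its ketone carbon C1 and the butanoyl-bearing carbon C2 are joined by a ring-closing Dieckmann C-acylation. In one operation the key step turns an enol lactone, (S)-3-methyl-3-prenyl-6-propyl-2H-pyran-2,4-dione, and lithiated methyl acetate into this carbocycle: Claisen attack on the lactone carbonyl unmasks a 1,3-diketone enolate, whose central carbon closes onto the new ester. The step exploits that C2 lies between two carbonyls and that the quaternary C4 (methyl, prenyl) cannot enolise, so its configuration, set by phase-transfer prenylation of a malonate, survives. The methylene bridge to the aryl ketone ring is added in the final step.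

Key step: step 7

Assumption: the (S,S)-catalyst of step 3 is taken, by analogy with related allylic electrophiles, to deliver the (S)-malonate 5; if the sense proved opposite, the (R,R)-catalyst would be used and nothing else changes.
Remark: enolised tricarbonyl compounds are drawn as one tautomer; CIP descriptors refer to the tautomer drawn.

Step 1
Reactants: 1 2,2,5-trimethyl-1,3-dioxane-4,6-dione
Product: 2 3-(tert-butoxy)-2-methyl-3-oxopropanoic acid (racemic)
Conditions: t-BuOH, reflux
Reagents that add atoms: tert-butanol, CC(C)(C)O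
Why: Alcoholysis of the activated cyclic diester opens the ring with loss of acetone and leaves the malonic half-ester; the α-carbon is configurationally labile, so no stereocontrol is needed here.

Step 2
Reactants: 2 3-(tert-butoxy)-2-methyl-3-oxopropanoic acid
Product: 3 1-tert-butyl 3-(2,2-diphenylethyl) 2-methylpropanedioate (racemic)
Conditions: Ph2CHCH2OH, N,N'-dicyclohexylcarbodiimide, 4-(dimethylamino)pyridine (cat.), CH2Cl2, 0 °C → rt
Reagents that add atoms: 2,2-diphenylethanol, OCC(c1ccccc1)c1ccccc1
Why: Steglich esterification places a base-labile primary ester next to the base-stable tert-butyl ester, the pair needed for the asymmetric alkylation and for later differentiation of the two carbonyl arms.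

Step 3
Reactants: 3 1-tert-butyl 3-(2,2-diphenylethyl) 2-methylpropanedioate; 4 1-bromo-3-methylbut-2-ene (prenyl bromide)
Product: 5 1-tert-butyl 3-(2,2-diphenylethyl) (S)-2-methyl-2-(3-methylbut-2-en-1-yl)propanedioate
Conditions: 4 (3 equiv), (S,S)-3,4,5-trifluorophenyl-NAS bromide (C56H34BrF6N, 5 mol %), 50% aq. KOH, toluene, −40 °C
Reagents that add atoms: none
Why: Enantioselective phase-transfer alkylation: the chiral N-spiro ammonium cation pairs with the malonate enolate, whose two different bulky esters let it distinguish the faces, and SN2 attack at the primary allylic carbon sets the quaternary stereocentre under catalyst control.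

Step 4
Reactants: 5 1-tert-butyl 3-(2,2-diphenylethyl) (S)-2-methyl-2-(3-methylbut-2-en-1-yl)propanedioate
Product: 6 (S)-3-(tert-butoxy)-2-methyl-2-(3-methylbut-2-en-1-yl)-3-oxopropanoic acid
Conditions: 1 M KOH, MeOH, rt; then 1 M HCl, 0 °C
Reagents that add atoms: potassium hydroxide, [K+].[OH-]
Why: Chemoselective saponification: hydroxide attacks the primary 2,2-diphenylethyl ester while the tert-butyl ester is shielded, and the fully substituted α-carbon cannot epimerise.

Step 5
Reactants: 6 (S)-3-(tert-butoxy)-2-methyl-2-(3-methylbut-2-en-1-yl)-3-oxopropanoic acid; 7 pentan-2-one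
Product: 9 tert-butyl (S)-2-methyl-2-(3-methylbut-2-en-1-yl)-3,5-dioxooctanoate, via acyl imidazole 8 (not isolated)
Conditions: 1,1'-carbonyldiimidazole, THF, rt, CO2 purged with N2; added to 7 (3.5 equiv)/LiN(iPr)2 (3.3 equiv), THF, −78 → 0 °C; 1 M HCl
Reagents that add atoms: 1,1'-carbonyldiimidazole, O=C(n1ccnc1)n1ccnc1 (its imidazolyl group is carried by 8 only)
Why: Crossed Claisen acylation: the kinetic methyl-side lithium enolate of 7 attacks the acyl imidazole far faster than the tert-butyl ester, and the further enolate equivalents absorb the released imidazole N–H and store the product as its diketonate, which prevents over-addition.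

Step 6
Reactants: 9 tert-butyl (S)-2-methyl-2-(3-methylbut-2-en-1-yl)-3,5-dioxooctanoate
Product: 12 (S)-3-methyl-3-(3-methylbut-2-en-1-yl)-6-propyl-2H-pyran-2,4(3H)-dione, via bis-silyl ester 10 (not isolated), via diketo acid 11 (not isolated)
Conditions: Me3SiOTf (3 equiv), 2,6-lutidine (4 equiv), CH2Cl2, 0 °C; pH 5 phosphate buffer, 0 °C; then N,N'-dicyclohexylcarbodiimide, CH2Cl2, 0 °C
Reagents that add atoms: trimethylsilyl trifluoromethanesulfonate, C[Si](C)(C)OS(=O)(=O)C(F)(F)F (its silyl groups are carried by 10 only)
Why: The silyl triflate cleaves the tert-butyl ester by loss of isobutene without protic acid, so the prenyl group and the enol are spared, and carbodiimide activation of the cold 3,5-diketo acid closes the enol lactone through the C5 enol oxygen (6-exo-trig lactonisation) before decarboxylation can compete.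

Step 7
Reactants: 12 (S)-3-methyl-3-(3-methylbut-2-en-1-yl)-6-propyl-2H-pyran-2,4(3H)-dione; 13 methyl acetate
Product: 15 (R)-2-butanoyl-3,5-dihydroxy-4-methyl-4-(3-methylbut-2-en-1-yl)cyclohexa-2,5-dien-1-one, via triketo ester 14 (not isolated)
Conditions: 13 (2.3 equiv), LiN(iPr)2 (2.2 equiv), THF, −78 °C; 12, −78 → 0 °C; then Mg(OMe)2 (2 equiv), MeOH, 65 °C; 1 M HCl
Reagents that add atoms: none
Why: The lithium enolate of 13 adds to the lactone carbonyl C2 of 12 (Claisen condensation on an enol ester), the ring opens by loss of the C6–O enolate, and a second enolate equivalent deprotonates the new β-keto ester to give the dianion of 14; in methanolic Mg(OMe)2 the central carbon of the 1,3-diketone (C6 of 14) attacks the ester carbonyl C1 and methoxide leaves (Dieckmann condensation), forming the C1–C2 bond of 15. The closest known reaction types are the carbanion ring-opening and recyclisation of enol lactones to cyclohexenones and the magnesium methoxide Claisen cyclisation of 3,5,7-triketo esters to acylphloroglucinols. The six-membered carbocycle closes in the 6-(enolexo)-exo-trig mode. No stereocentre is formed: the quaternary carbon has no α-hydrogen and is carried through unchanged, so the configuration set in step 3 is retained. The step needs acyl attack instead of conjugate attack on 12, and C-acylation instead of aldol closure or retro-Claisen cleavage of 14. These are secured because the fully substituted, propyl-bearing C6 of 12 is a poor acceptor for a lithium ester enolate at −78 °C, the quaternary carbon rules out an aromatising aldol or pyrone pathway, both flanking ketones are protected as chelated enolates, and only the Dieckmann product leaves the equilibria irreversibly as its strongly stabilised triketone enolate.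

Step 8
Reactants: 16 5-methoxybenzene-1,3-diol; 17 hexanoyl chloride
Product: 18 1-(2,4-dihydroxy-6-methoxyphenyl)hexan-1-one
Conditions: AlCl3 (3 equiv), CH2Cl2/PhNO2, 0 °C → rt; aq. HCl work-up; chromatography to remove the symmetric regioisomer
Reagents that add atoms: none
Why: Friedel–Crafts acylation of the phloroglucinol monomethyl ether, in which attack at C4/C6 (two equivalent sites, each para to a hydroxyl) should outweigh attack at C2, the symmetric 2,6-dihydroxy-4-methoxy isomer being separated.

Step 9
Reactants: 15 (R)-2-butanoyl-3,5-dihydroxy-4-methyl-4-(3-methylbut-2-en-1-yl)cyclohexa-2,5-dien-1-one; 18 1-(2,4-dihydroxy-6-methoxyphenyl)hexan-1-one; 19 N,N-dimethylmethaniminium iodide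
Product: 21 (R)-2-butanoyl-6-[(3-hexanoyl-2,6-dihydroxy-4-methoxyphenyl)methyl]-3,5-dihydroxy-4-methyl-4-(3-methylbut-2-en-1-yl)cyclohexa-2,5-dien-1-one, via Mannich base 20 (not isolated)
Conditions: 19 (1.0 equiv), NaOAc (1.1 equiv), MeCN, 0 °C → rt; then 18 (1.5 equiv), 60 °C
Reagents that add atoms: none
Why: Mannich reaction at the only ring C–H of 15, then loss of dimethylamine to the 6-methylene trione and Michael addition of 18 through C3, the position ortho to both free hydroxyls (the site favoured in C-alkylation of 2,4-dihydroxyaryl ketones), followed by rearomatisation; the stereocentre is not involved.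

Compound list
1 | 2,2,5-trimethyl-1,3-dioxane-4,6-dione | CC1C(=O)OC(C)(C)OC1=O | starting material
2 | 3-(tert-butoxy)-2-methyl-3-oxopropanoic acid (racemic) | CC(C(=O)O)C(=O)OC(C)(C)C | intermediate
3 | 1-tert-butyl 3-(2,2-diphenylethyl) 2-methylpropanedioate (racemic) | CC(C(=O)OCC(c1ccccc1)c1ccccc1)C(=O)OC(C)(C)C | intermediate
4 | 1-bromo-3-methylbut-2-ene (prenyl bromide) | CC(C)=CCBr | starting material
5 | 1-tert-butyl 3-(2,2-diphenylethyl) (S)-2-methyl-2-(3-methylbut-2-en-1-yl)propanedioate | CC(C)(C)OC(=O)[C@@](C)(CC=C(C)C)C(=O)OCC(c1ccccc1)c1ccccc1 | intermediate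
6 | (S)-3-(tert-butoxy)-2-methyl-2-(3-methylbut-2-en-1-yl)-3-oxopropanoic acid | CC(C)(C)OC(=O)[C@@](C)(CC=C(C)C)C(=O)O | intermediate
7 | pentan-2-one | CCCC(C)=O | starting material
8 | tert-butyl (S)-3-(1H-imidazol-1-yl)-2-methyl-2-(3-methylbut-2-en-1-yl)-3-oxopropanoate (acyl imidazole, not isolated) | CC(C)(C)OC(=O)[C@@](C)(CC=C(C)C)C(=O)n1ccnc1 | intermediate
9 | tert-butyl (S)-2-methyl-2-(3-methylbut-2-en-1-yl)-3,5-dioxooctanoate | CC(C)(C)OC(=O)[C@@](C)(CC=C(C)C)C(=O)CC(=O)CCC | intermediate
10 | trimethylsilyl (S)-2-methyl-2-(3-methylbut-2-en-1-yl)-3-oxo-5-(trimethylsilyloxy)oct-4-enoate (enol ether geometry not defined, not isolated) | C[Si](C)(C)OC(=O)[C@@](C)(CC=C(C)C)C(=O)C=C(CCC)O[Si](C)(C)C | intermediate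
11 | (S)-2-methyl-2-(3-methylbut-2-en-1-yl)-3,5-dioxooctanoic acid (not isolated) | OC(=O)[C@@](C)(CC=C(C)C)C(=O)CC(=O)CCC | intermediate
12 | (S)-3-methyl-3-(3-methylbut-2-en-1-yl)-6-propyl-2H-pyran-2,4(3H)-dione | CCCC1=CC(=O)[C@](C)(CC=C(C)C)C(=O)O1 | intermediate
13 | methyl acetate | COC(C)=O | starting material
14 | methyl (S)-4-methyl-4-(3-methylbut-2-en-1-yl)-3,5,7-trioxodecanoate (not isolated) | COC(=O)CC(=O)[C@@](C)(CC=C(C)C)C(=O)CC(=O)CCC | intermediate
15 | (R)-2-butanoyl-3,5-dihydroxy-4-methyl-4-(3-methylbut-2-en-1-yl)cyclohexa-2,5-dien-1-one | O=C1C=C(O)[C@@](C)(CC=C(C)C)C(O)=C1C(=O)CCC | intermediate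
16 | 5-methoxybenzene-1,3-diol | COc1cc(O)cc(O)c1 | starting material
17 | hexanoyl chloride | CCCCCC(=O)Cl | starting material
18 | 1-(2,4-dihydroxy-6-methoxyphenyl)hexan-1-one | CCCCCC(=O)c1c(OC)cc(O)cc1O | intermediate
19 | N,N-dimethylmethaniminium iodide | C[N+](C)=C.[I-] | starting material
20 | (R)-2-butanoyl-6-[(dimethylamino)methyl]-3,5-dihydroxy-4-methyl-4-(3-methylbut-2-en-1-yl)cyclohexa-2,5-dien-1-one (Mannich base, not isolated) | CN(C)CC1=C(O)[C@@](C)(CC=C(C)C)C(O)=C(C(=O)CCC)C1=O | intermediate
21 | (R)-2-butanoyl-6-[(3-hexanoyl-2,6-dihydroxy-4-methoxyphenyl)methyl]-3,5-dihydroxy-4-methyl-4-(3-methylbut-2-en-1-yl)cyclohexa-2,5-dien-1-one | CCCCCC(=O)c1c(OC)cc(O)c(CC2=C(O)[C@@](C)(CC=C(C)C)C(O)=C(C(=O)CCC)C2=O)c1O | target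

Total steps: 9. Longest linear sequence: 8 (steps 1–7 and 9).

Steps most likely to fail

Step 7. The ester enolate may add in conjugate fashion to C6 of 12 or deprotonate its propyl group instead of attacking the lactone carbonyl, and ring closure of the dianion may lose out to aldol closure or retro-Claisen cleavage. The fallback sets out from 12 and comes back at 15. The lactone 12 is opened under non-basic conditions by C-acylation of 2,2-dimethyl-1,3-dioxane-4,6-dione (4-(dimethylamino)pyridine, 1.2 equiv, CH2Cl2, 0 °C → rt) to give 2,2-dimethyl-5-[(S)-2-methyl-2-(3-methylbut-2-en-1-yl)-3,5-dioxooctanoyl]-1,3-dioxane-4,6-dione F1. Methanolysis of F1 (MeOH, 65 °C, with loss of acetone and carbon dioxide) gives the triketo ester 14, now isolated and purified. The Dieckmann closure of 14 is then run as a separate step with Mg(OMe)2 in MeOH to give 15.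

Step 9. The arene may attack through C5 instead of C3 and so place the bridge next to the methoxy group, and 15 may condense with itself. The fallback sets out from 15 and comes back at 21, fixing the bridge carbon by symmetry. Commercial 2,6-dihydroxy-4-methoxybenzaldehyde, whose two free ring positions are equivalent, is acylated with 17 (AlCl3, CH2Cl2/PhNO2) to 3-hexanoyl-2,6-dihydroxy-4-methoxybenzaldehyde F2. Knoevenagel condensation of F2 with 15 (L-proline cat., CH2Cl2/EtOH, rt) gives the arylidene trione (S)-2-butanoyl-6-[(3-hexanoyl-2,6-dihydroxy-4-methoxyphenyl)methylidene]-3-hydroxy-4-methyl-4-(3-methylbut-2-en-1-yl)cyclohex-2-ene-1,5-dione F3, which is not isolated. F3 is reduced in the same flask by conjugate hydride transfer from diethyl 2,6-dimethyl-1,4-dihydropyridine-3,5-dicarboxylate to give 21.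

Step 6. The free β-keto acid 11 may decarboxylate before it lactonises, and acid may induce cyclisation of the prenyl group onto the enol. The fallback sets out from 6 and comes back at 14, so that no β-keto acid is ever formed. Acid 6 is converted (1,1'-carbonyldiimidazole, then N,O-dimethylhydroxylamine hydrochloride) into tert-butyl (S)-3-[methoxy(methyl)amino]-2-methyl-2-(3-methylbut-2-en-1-yl)-3-oxopropanoate F4. Cleavage of the tert-butyl ester (Me3SiOTf, 2,6-lutidine, then buffer) gives the stable malonamic acid (S)-3-[methoxy(methyl)amino]-2-methyl-2-(3-methylbut-2-en-1-yl)-3-oxopropanoic acid F5. Decarboxylative Claisen homologation (1,1'-carbonyldiimidazole, then Mg(O2CCH2CO2Me)2, THF) gives methyl (R)-5-[methoxy(methyl)amino]-4-methyl-4-(3-methylbut-2-en-1-yl)-3,5-dioxopentanoate F6. Addition of the lithium enolate of 7 (3 equiv, LiN(iPr)2, THF, −78 → 0 °C) to the N-methoxy-N-methylamide of F6 gives 14, which is cyclised to 15 with Mg(OMe)2 in MeOH as in step 7.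

Further compounds
F1 | step 7 | 2,2-dimethyl-5-[(S)-2-methyl-2-(3-methylbut-2-en-1-yl)-3,5-dioxooctanoyl]-1,3-dioxane-4,6-dione | CC1(C)OC(=O)C(C(=O)[C@@](C)(CC=C(C)C)C(=O)CC(=O)CCC)C(=O)O1
F2 | step 9 | 3-hexanoyl-2,6-dihydroxy-4-methoxybenzaldehyde | CCCCCC(=O)c1c(OC)cc(O)c(C=O)c1O
F3 | step 9 | (S)-2-butanoyl-6-[(3-hexanoyl-2,6-dihydroxy-4-methoxyphenyl)methylidene]-3-hydroxy-4-methyl-4-(3-methylbut-2-en-1-yl)cyclohex-2-ene-1,5-dione (alkene geometry not defined) | CCCCCC(=O)c1c(OC)cc(O)c(C=C2C(=O)[C@@](C)(CC=C(C)C)C(O)=C(C(=O)CCC)C2=O)c1O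
F4 | step 6 | tert-butyl (S)-3-[methoxy(methyl)amino]-2-methyl-2-(3-methylbut-2-en-1-yl)-3-oxopropanoate | CC(C)(C)OC(=O)[C@@](C)(CC=C(C)C)C(=O)N(C)OC
F5 | step 6 | (S)-3-[methoxy(methyl)amino]-2-methyl-2-(3-methylbut-2-en-1-yl)-3-oxopropanoic acid | OC(=O)[C@@](C)(CC=C(C)C)C(=O)N(C)OC
F6 | step 6 | methyl (R)-5-[methoxy(methyl)amino]-4-methyl-4-(3-methylbut-2-en-1-yl)-3,5-dioxopentanoate | COC(=O)CC(=O)[C@@](C)(CC=C(C)C)C(=O)N(C)OC
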